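If a quick number for this flask is what you need, I take your hunch that the reaction is over by the reading and test it by going round twice.

substrate 5.0 mM; reagent 20.0 mM; time 1.5 min

    substrate + reagent → intermediate + by-product (k1 = 16 L mol⁻¹ s⁻¹)
    intermediate ⇌ target (K2 = 10, k2 = 9.0 s⁻¹)
    intermediate ⇌ isomer of the product (K3 = 2.0, k3 = 4.2 s⁻¹)

- the state of affairs at 1.5 min: stopped, and by what, or still going (the reagent has run out first / forward and back rates have come level / it is still moving / all of the substrate has reacted)
- how much of the substrate has reacted by 1.5 min
- how much target there is at 1.5 min, in percent of the substrate charged
- how much isomer of the product there is at 1.5 min, in percent of the substrate charged

- the reaction counts as stopped when no species that holds the substrate changes by six tenths of a point or more over the second half of the time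
- run time (flask): 1.5 min

On the first round I treat step one as pseudo-first-order, with the reagent held at its charge. The substrate half-life is then 2.17 s, much shorter than the run of 90 s, and the exponent of the decay is large:

rate constant × reagent as charged × time = 28.8

That answer has the substrate reacting away, and the substrate is the limiting reagent, since its charge is less than the reagent's. So I put back the reagent that this leaves and go round again:

rate constant × (reagent charged − substrate charged) × time = 21.6

This gives a conversion of >99.9%.

Each by its own step alone, both ways together, the intermediate relaxes with the target in a half-life of 0.0700 s and with the isomer of the product in 0.110 s, both much shorter than the substrate's, so I take the three forms to stay at equilibrium as they are made: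

10 / (1 + 10 + 2.0) = 76.9%

I call this the target share: the part of the reacted substrate that stands as target while intermediate, target and isomer of the product are at equilibrium. I therefore commit to 76.9% of target and 15.4% of isomer of the product.

The forecast reads all of the substrate has reacted, with 100% conversion, 76.9% of target and 15.4% of isomer of the product, on the ground that “the equilibrium only sets the product split”.

The simulation gives all of the substrate has reacted, with 100% conversion, 76.9% of target and 15.4% of isomer of the product. In this flask 0% of the substrate and 75% of the reagent remain at 1.50 min. With 8.91% of the substrate still there at 0.150 min, the target share gives 70.0% of target, and this flask reads 69.7%. In the neighbour charged with 5.0 mM of reagent, 12.2% of the substrate remains at 1.50 min, so the target share gives 67.5%, and that neighbour reads 67.5%.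

(The constants were chosen freely; the flask was simulated.)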